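**Strategy.** With the bicycle numbered as 3,7-dioxabicyclo[3.3.0]octane (C1 carbinol bridgehead, C2 guaiacyl carbon, O3, C4, C5 bridgehead CH, C6 veratryl carbon, O7, C8), the target is an isomer of an acyclic ketone. The C1 tertiary alcohol is a latent ketone, C5–C6 a latent electron-rich styrene and O7 a primary alcohol. A photocatalytic, redox-neutral ketyl–olefin cyclisation with radical–polar crossover closes ring A (C1–C5) and ring B (O7–C6) in one operation from the (R)-configured veratryl-cinnamyl ether of an α′-hydroxy ketone, whose single stereocentre C2 dictates C1, C5 and C6. That ether stems from an enantioselective carbene O–H insertion.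

Key step: step 6

Remarks on the chemistry:
- Ring A is C1–C2–O3–C4–C5 and ring B is C5–C6–O7–C8–C1.
- The phenol is carried as its triisopropylsilyl ether, because a free ArO–H would compete in the carbene insertion of step 3 and be deprotonated in step 4.
- Assumption: in step 3 the ligand antipode that delivers the (R)-ether is used; the sense of induction is to be confirmed on the first batch.

**Step 1**
Reactants: 1 methyl 2-(4-hydroxy-3-methoxyphenyl)acetate (methyl homovanillate); 2 chlorotriisopropylsilane
Product: 3 methyl 2-[3-methoxy-4-(triisopropylsilyloxy)phenyl]acetate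
Conditions: TIPSCl, imidazole, DMF, 25 °C
Reagents that add atoms: chlorotriisopropylsilane, CC(C)[Si](Cl)(C(C)C)C(C)C
Why: Imidazole-promoted O-silylation of the phenol should give a robust aryl silyl ether that tolerates the base, carbene and organolithium steps that follow.

**Step 2**
Reactants: 3 methyl 2-[3-methoxy-4-(triisopropylsilyloxy)phenyl]acetate; 4 4-acetamidobenzenesulfonyl azide (p-ABSA)
Product: 5 methyl 2-diazo-2-[3-methoxy-4-(triisopropylsilyloxy)phenyl]acetate
Conditions: p-ABSA, DBU, MeCN, 0 to 25 °C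
Reagents that add atoms: 4-acetamidobenzenesulfonyl azide, CC(=O)Nc1ccc(cc1)S(=O)(=O)N=[N+]=[N-]
Why: Regitz diazo transfer should occur at the benzylic, ester-activated methylene, the only acidic C–H position in 3.

**Step 3**
Reactants: 5 methyl 2-diazo-2-[3-methoxy-4-(triisopropylsilyloxy)phenyl]acetate; 6 (E)-3-(3,4-dimethoxyphenyl)prop-2-en-1-ol
Product: 7 methyl (R)-2-{[(E)-3-(3,4-dimethoxyphenyl)prop-2-en-1-yl]oxy}-2-[3-methoxy-4-(triisopropylsilyloxy)phenyl]acetate
Conditions: FeCl2·4H2O (5 mol%), spiro bis(oxazoline) ligand (Sa,S,S)-Ph-SpiroBOX or its antipode as needed for R (6 mol%), NaB[3,5-(CF3)2C6H3]4 (6 mol%), CHCl3, 40 °C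
Reagents that add atoms: (E)-3-(3,4-dimethoxyphenyl)prop-2-en-1-ol, COc1ccc(/C=C/CO)cc1OC
Why: Iron-catalysed enantioselective carbene insertion into the O–H bond of an allylic alcohol should form the C2–O3 ether and set C2 as R through the ligand-controlled proton shift, this catalyst class favouring O–H insertion over cyclopropanation of the styrene.

**Step 4**
Reactants: 7 methyl (R)-2-{[(E)-3-(3,4-dimethoxyphenyl)prop-2-en-1-yl]oxy}-2-[3-methoxy-4-(triisopropylsilyloxy)phenyl]acetate; 8 chloroiodomethane
Product: 10 (R)-1-chloro-3-{[(E)-3-(3,4-dimethoxyphenyl)prop-2-en-1-yl]oxy}-3-[3-methoxy-4-(triisopropylsilyloxy)phenyl]propan-2-one, via lithium hemiketal alkoxide 9 (not isolated)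
Conditions: ICH2Cl (2.5 equiv), MeLi·LiBr (2.4 equiv, slow addition), THF, −78 °C; sat. aq. NH4Cl at −78 °C
Reagents that add atoms: chloroiodomethane, ClCI
Why: Chloromethyllithium made in situ by iodine–lithium exchange should add to the ester (carbenoid homologation of esters to chloromethyl ketones), the tetrahedral adduct 9 surviving at −78 °C so that over-addition is avoided, and the Barbier mode keeping free organolithium away from the C2 hydrogen.

**Step 5**
Reactants: 10 (R)-1-chloro-3-{[(E)-3-(3,4-dimethoxyphenyl)prop-2-en-1-yl]oxy}-3-[3-methoxy-4-(triisopropylsilyloxy)phenyl]propan-2-one; 11 sodium formate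
Product: 13 (R)-1-{[(E)-3-(3,4-dimethoxyphenyl)prop-2-en-1-yl]oxy}-3-hydroxy-1-[3-methoxy-4-(triisopropylsilyloxy)phenyl]propan-2-one, via formate ester 12 (not isolated)
Conditions: HCO2Na (3 equiv), NaI (10 mol%), EtOH–H2O (4:1), 50 °C
Reagents that add atoms: sodium formate, [Na+].[O-]C=O
Why: SN2 displacement of the ketone-activated chloride by formate, followed by hydrolysis of the labile formate ester in the same medium, should free the C8 hydroxyl under near-neutral conditions that leave C2 untouched.

**Step 6**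
Reactants: 13 (R)-1-{[(E)-3-(3,4-dimethoxyphenyl)prop-2-en-1-yl]oxy}-3-hydroxy-1-[3-methoxy-4-(triisopropylsilyloxy)phenyl]propan-2-one
Product: 17 (1S,2R,5R,6S)-6-(3,4-dimethoxyphenyl)-2-[3-methoxy-4-(triisopropylsilyloxy)phenyl]-3,7-dioxabicyclo[3.3.0]octan-1-ol, via ketyl radical 14 (not isolated), via benzylic radical 15 (not isolated), via benzylic cation 16 (not isolated)
Conditions: fac-Ir(ppy)3 (2 mol%), (PhO)2P(O)OH (20 mol%), degassed MeCN (0.02 M), 450 nm LEDs, 25 °C
Reagents that add atoms: none
Why: Proposed new method: excited fac-Ir(ppy)3 and diphenyl phosphate should transfer an electron and a proton to the C1 ketone of 13 to give ketyl radical 14, which adds 5-exo-trig to C5 of the styrene (C1–C5, ring A) to give benzylic radical 15; the oxidised photocatalyst (tetravalent iridium) then converts this veratryl-stabilised radical into cation 16, and the C8 hydroxyl closes ring B by 5-exo-trig capture at C6 (O7–C6) with return of the proton, so the step is a catalytic, redox-neutral isomerisation. The closest known reaction types are the photoredox proton-coupled ketyl–olefin cyclisation of ketones and the photoredox radical–polar crossover oxy-alkylation of styrenes; new is their merger on an aliphatic α,α′-dioxygenated ketone without terminal reductant or oxidant. C2 should control the radical closure through a chair-like Beckwith–Houk transition state with its aryl group pseudo-equatorial, which places that group trans to the new C5–C6 bond, while the hydroxymethyl group on the ketyl carbon goes cis to C6 and the ketyl oxygen anti, fixing C1 and C5. Only this cis arrangement lets O7 reach C6, so the cis ring fusion is self-checking, and C6 is set by capture of the cation in its A(1,3)-minimised conformer (H5 eclipsing the veratryl group), which puts the aryl group on the convex face. The step needs 5-exo over 6-endo closure and cyclisation faster than back electron transfer or loss of the C2 alkoxide from the ketyl: the styrene acceptor (benzylic radical) secures the first, the neutral protonated ketyl and the fast closure the second, and the two methoxy groups make 15 easy for the catalyst to oxidise.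

**Step 7**
Reactants: 17 (1S,2R,5R,6S)-6-(3,4-dimethoxyphenyl)-2-[3-methoxy-4-(triisopropylsilyloxy)phenyl]-3,7-dioxabicyclo[3.3.0]octan-1-ol
Product: 18 (1S,2R,5R,6S)-6-(3,4-dimethoxyphenyl)-2-(4-hydroxy-3-methoxyphenyl)-3,7-dioxabicyclo[3.3.0]octan-1-ol (CNP0141816.1)
Conditions: TBAF (1.1 equiv), AcOH (1.1 equiv), THF, 0 °C
Reagents that add atoms: none
Why: Fluoride-induced cleavage of the aryl silyl ether, buffered with acetic acid, should free the phenol without exposing the ionisable benzylic ethers to strong base or acid, so no stereocentre is affected.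

**Compound list**

1 | methyl 2-(4-hydroxy-3-methoxyphenyl)acetate | COC(=O)Cc1ccc(O)c(OC)c1 | starting material
2 | chlorotriisopropylsilane | CC(C)[Si](Cl)(C(C)C)C(C)C | starting material
3 | methyl 2-[3-methoxy-4-(triisopropylsilyloxy)phenyl]acetate | COC(=O)Cc1ccc(O[Si](C(C)C)(C(C)C)C(C)C)c(OC)c1 | intermediate
4 | 4-acetamidobenzenesulfonyl azide | CC(=O)Nc1ccc(cc1)S(=O)(=O)N=[N+]=[N-] | starting material
5 | methyl 2-diazo-2-[3-methoxy-4-(triisopropylsilyloxy)phenyl]acetate | COC(=O)C(=[N+]=[N-])c1ccc(O[Si](C(C)C)(C(C)C)C(C)C)c(OC)c1 | intermediate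
6 | (E)-3-(3,4-dimethoxyphenyl)prop-2-en-1-ol | COc1ccc(/C=C/CO)cc1OC | starting material
7 | methyl (R)-2-{[(E)-3-(3,4-dimethoxyphenyl)prop-2-en-1-yl]oxy}-2-[3-methoxy-4-(triisopropylsilyloxy)phenyl]acetate | COc1cc([C@@H](OC/C=C/c2ccc(OC)c(OC)c2)C(=O)OC)ccc1O[Si](C(C)C)(C(C)C)C(C)C | intermediate
8 | chloroiodomethane | ClCI | starting material
9 | lithium hemiketal alkoxide from addition of chloromethyllithium to the ester carbonyl of 7 (C2 R, new centre undefined) | COc1cc([C@@H](OC/C=C/c2ccc(OC)c(OC)c2)C([O-])(OC)CCl)ccc1O[Si](C(C)C)(C(C)C)C(C)C.[Li+] | intermediate (not isolated)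
10 | (R)-1-chloro-3-{[(E)-3-(3,4-dimethoxyphenyl)prop-2-en-1-yl]oxy}-3-[3-methoxy-4-(triisopropylsilyloxy)phenyl]propan-2-one | COc1cc([C@@H](OC/C=C/c2ccc(OC)c(OC)c2)C(=O)CCl)ccc1O[Si](C(C)C)(C(C)C)C(C)C | intermediate
11 | sodium formate | [Na+].[O-]C=O | starting material
12 | (R)-3-{[(E)-3-(3,4-dimethoxyphenyl)prop-2-en-1-yl]oxy}-3-[3-methoxy-4-(triisopropylsilyloxy)phenyl]-2-oxopropyl formate | COc1cc([C@@H](OC/C=C/c2ccc(OC)c(OC)c2)C(=O)COC=O)ccc1O[Si](C(C)C)(C(C)C)C(C)C | intermediate (not isolated)
13 | (R)-1-{[(E)-3-(3,4-dimethoxyphenyl)prop-2-en-1-yl]oxy}-3-hydroxy-1-[3-methoxy-4-(triisopropylsilyloxy)phenyl]propan-2-one | COc1cc([C@@H](OC/C=C/c2ccc(OC)c(OC)c2)C(=O)CO)ccc1O[Si](C(C)C)(C(C)C)C(C)C | intermediate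
14 | neutral ketyl (α-hydroxyalkyl) radical at C1 of 13, C2 R | COc1cc([C@@H](OC/C=C/c2ccc(OC)c(OC)c2)[C](O)CO)ccc1O[Si](C(C)C)(C(C)C)C(C)C | intermediate (not isolated)
15 | (2R,3S,4S)-3-hydroxy-3-(hydroxymethyl)-2-[3-methoxy-4-(triisopropylsilyloxy)phenyl]tetrahydrofuran-4-yl(3,4-dimethoxyphenyl)methyl radical | COc1cc([C@H]2OC[C@H]([CH]c3ccc(OC)c(OC)c3)[C@]2(O)CO)ccc1O[Si](C(C)C)(C(C)C)C(C)C | intermediate (not isolated)
16 | the corresponding (3,4-dimethoxyphenyl)methyl cation, same ring configuration as 15 | COc1cc([C@H]2OC[C@H]([CH+]c3ccc(OC)c(OC)c3)[C@]2(O)CO)ccc1O[Si](C(C)C)(C(C)C)C(C)C | intermediate (not isolated)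
17 | (1S,2R,5R,6S)-6-(3,4-dimethoxyphenyl)-2-[3-methoxy-4-(triisopropylsilyloxy)phenyl]-3,7-dioxabicyclo[3.3.0]octan-1-ol | COc1cc([C@H]2OC[C@@H]3[C@@H](c4ccc(OC)c(OC)c4)OC[C@]23O)ccc1O[Si](C(C)C)(C(C)C)C(C)C | intermediate
18 | (1S,2R,5R,6S)-6-(3,4-dimethoxyphenyl)-2-(4-hydroxy-3-methoxyphenyl)-3,7-dioxabicyclo[3.3.0]octan-1-ol | COc1cc([C@H]2OC[C@@H]3[C@@H](c4ccc(OC)c(OC)c4)OC[C@]23O)ccc1O | target

**Step count and risks**

Total step count: 7. Longest linear sequence: 7 steps.

Steps most likely to fail:

Step 6. The excited catalyst may not reduce the aliphatic ketone, the ketyl may expel the C2 alkoxide before it cyclises, or ring B may close with poor facial selectivity at C6. The fallback uses known chemistry in two operations and sets out from 13. SmI2 with HMPA and tBuOH in THF at −78 °C should effect the reductive ketyl–olefin cyclisation (chelated divalent samarium ketyl, same anti sense) to (2R,3S,4S)-4-(3,4-dimethoxybenzyl)-3-(hydroxymethyl)-2-[3-methoxy-4-(triisopropylsilyloxy)phenyl]tetrahydrofuran-3-ol F1. DDQ in CH2Cl2 at 0 °C should then abstract hydride from the 3,4-dimethoxybenzylic CH2, and the primary alcohol should capture the cation (oxidative benzylic C–H etherification), which returns to the route at 17.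

Step 3. The metal carbene may cyclopropanate the electron-rich styrene, the allylic oxonium ylide may rearrange, or the enantioselectivity may be insufficient. The fallback sets out from 5. Dimethyldioxirane in acetone at 0 °C should oxidise the diazo group to give methyl 2-[3-methoxy-4-(triisopropylsilyloxy)phenyl]-2-oxoacetate F2. Asymmetric transfer hydrogenation with RuCl(p-cymene)[(S,S)-TsDPEN] (or its antipode, as required for R) and HCO2H/Et3N should give methyl (R)-2-hydroxy-2-[3-methoxy-4-(triisopropylsilyloxy)phenyl]acetate F3. O-Alkylation with Ag2O and (E)-4-(3-bromoprop-1-en-1-yl)-1,2-dimethoxybenzene F4 (made from 6 with PBr3 in Et2O at 0 °C) in CH2Cl2 should return to the route at 7.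

Step 4. The organolithium may remove the acidic C2 hydrogen, eroding configuration, or the carbenoid may add twice. The fallback sets out from 7. Dimethylsulfoxonium methylide (Me3S(O)I, KOtBu, THF) should convert the ester, without a strongly basic carbanion, into dimethylsulfoxonium (R)-3-{[(E)-3-(3,4-dimethoxyphenyl)prop-2-en-1-yl]oxy}-3-[3-methoxy-4-(triisopropylsilyloxy)phenyl]-2-oxopropylide F5. One equivalent of HCl in THF should protonate the ylide carbon, and chloride should displace dimethyl sulfoxide, which returns to the route at 10.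

**Further compounds**

F1 | step 6 | (2R,3S,4S)-4-(3,4-dimethoxybenzyl)-3-(hydroxymethyl)-2-[3-methoxy-4-(triisopropylsilyloxy)phenyl]tetrahydrofuran-3-ol | COc1cc([C@H]2OC[C@H](Cc3ccc(OC)c(OC)c3)[C@]2(O)CO)ccc1O[Si](C(C)C)(C(C)C)C(C)C
F2 | step 3 | methyl 2-[3-methoxy-4-(triisopropylsilyloxy)phenyl]-2-oxoacetate | COC(=O)C(=O)c1ccc(O[Si](C(C)C)(C(C)C)C(C)C)c(OC)c1
F3 | step 3 | methyl (R)-2-hydroxy-2-[3-methoxy-4-(triisopropylsilyloxy)phenyl]acetate | COc1cc([C@@H](O)C(=O)OC)ccc1O[Si](C(C)C)(C(C)C)C(C)C
F4 | step 3 | (E)-4-(3-bromoprop-1-en-1-yl)-1,2-dimethoxybenzene | COc1ccc(/C=C/CBr)cc1OC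
F5 | step 4 | dimethylsulfoxonium (R)-3-{[(E)-3-(3,4-dimethoxyphenyl)prop-2-en-1-yl]oxy}-3-[3-methoxy-4-(triisopropylsilyloxy)phenyl]-2-oxopropylide | COc1cc([C@@H](OC/C=C/c2ccc(OC)c(OC)c2)C(=O)C=S(C)(C)=O)ccc1O[Si](C(C)C)(C(C)C)C(C)C
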